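**Plan**

Numbering: ring A is C1 (OH), C2 (Br), C3 (H), C4 (O-aryl), C5 (Br), C6 (Br). Ring B is C1' (O), C2' (OH), C3' (Br), C4' (Br), C5' (OH), C6' (Br).
Cuts, in order: the two O–CH3 bonds masking the ring B hydroquinone; the C2–Br and C6–Br bonds of ring A together with its aromaticity; the C4–O ether bond, made while C4 is still an sp3 carbinol carbon; the three C–Br bonds of ring B.
Enabling feature: both carbons ortho to the C1 hydroxyl (C2, C6) carry bromine and the para carbon C4 carries the ether oxygen. The third bromine (C5) is meta to OH, where phenol bromination cannot place it, so C1–C6–C5–C4 is read as the O=C–CH=C(Br)–CH(OAr) unit of a 3-bromo-4-aryloxycyclohex-2-enone.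
Forward order: ring B is perbrominated as an arene. Ring A starts as a six-membered enone ketal, gains the future C5 bromine as a vinyl bromide, is joined to ring B by Mitsunobu etherification, is unmasked, then aromatised and dibrominated in one flask. Demethylation ends the route, and no ring is closed anywhere.
Stereochemistry: the target has no stereocentre. Every sp3 centre met on the way is racemic and disappears when ring A becomes aromatic.

Key step: step 6

Assumption: 2,5-dimethoxyphenol 1 and 1,4-dioxaspiro[4.5]dec-6-en-8-one 2 are taken as catalogue compounds, and all sp3 intermediates are used as racemates.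

Step 1
Reactants: 1 2,5-dimethoxyphenol
Product: 3 3,4,6-tribromo-2,5-dimethoxyphenol
Conditions: Br2 (3.3 equiv), AcOH, rt → 60 °C; aq. NaHSO3 quench
Reagents that add atoms: bromine, BrBr
Why: Electrophilic aromatic bromination taken to exhaustion: C4 and C6 (para and ortho to OH) should react at room temperature and the last free carbon, C3 ortho to the C2 methoxy group, on warming, after which no ring position is left to over-react.

Step 2
Reactants: 2 1,4-dioxaspiro[4.5]dec-6-en-8-one
Product: 5 7-bromo-1,4-dioxaspiro[4.5]dec-6-en-8-one, via trans-dibromo ketone 4 (not isolated)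
Conditions: Br2 (1.05 equiv), CH2Cl2, 0 °C; then Et3N (1.5 equiv), 0 °C → rt
Reagents that add atoms: bromine, BrBr
Why: Standard α-bromination of a cyclic enone by bromine addition and base-induced dehydrobromination: Et3N removes the acidic C7 hydrogen of 4 and expels the C6 bromide, and the amine keeps the medium basic so that the dioxolane is untouched.

Step 3
Reactants: 5 7-bromo-1,4-dioxaspiro[4.5]dec-6-en-8-one
Product: 6 (±)-7-bromo-1,4-dioxaspiro[4.5]dec-6-en-8-ol
Conditions: NaBH4, CeCl3·7H2O, MeOH, −20 → 0 °C; aq. NaHCO3
Reagents that add atoms: none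
Why: Luche reduction: the CeCl3-modified borohydride delivers hydride 1,2 to the bromo enone without touching the vinyl bromide or the ketal, and the new C8 carbinol centre forms as a racemate, which is harmless because this carbon ends up sp2.

Step 4
Reactants: 6 (±)-7-bromo-1,4-dioxaspiro[4.5]dec-6-en-8-ol; 3 3,4,6-tribromo-2,5-dimethoxyphenol
Product: 7 (±)-7-bromo-8-(3,4,6-tribromo-2,5-dimethoxyphenoxy)-1,4-dioxaspiro[4.5]dec-6-ene
Conditions: PPh3 (1.5 equiv), DIAD (1.5 equiv), THF (concentrated), 0 °C → rt
Reagents that add atoms: none
Why: Mitsunobu etherification: the acidic tribromophenol protonates the PPh3–DIAD adduct readily and its oxygen displaces the activated hydroxyl at C8 by SN2 (inversion, irrelevant in a racemate), the SN2' site C6 is shielded by the adjacent quaternary ketal carbon, and phenols flanked by one halogen and one methoxy group are established partners for 2-halocyclohex-2-enols in this reaction.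

Step 5
Reactants: 7 (±)-7-bromo-8-(3,4,6-tribromo-2,5-dimethoxyphenoxy)-1,4-dioxaspiro[4.5]dec-6-ene
Product: 8 (±)-3-bromo-4-(3,4,6-tribromo-2,5-dimethoxyphenoxy)cyclohex-2-en-1-one
Conditions: TFA, H2O, CH2Cl2, 0 °C → rt
Reagents that add atoms: water, O
Why: Acid-catalysed hydrolysis of an allylic dioxolane through its conjugated oxocarbenium ion, run with a halide-free acid so that the emerging β-bromo enone (a vinylogous acyl bromide) cannot exchange its halogen, while the aryl ethers and aryl bromides are inert.

Step 6
Reactants: 8 (±)-3-bromo-4-(3,4,6-tribromo-2,5-dimethoxyphenoxy)cyclohex-2-en-1-one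
Product: 13 2,3,6-tribromo-4-(3,4,6-tribromo-2,5-dimethoxyphenoxy)phenol, via 6-bromo ketone 9 (not isolated), via 4H-dienone 10 (not isolated), via monobromophenol 11 (not isolated), via dibromophenol 12 (not isolated)
Conditions: Br2 (3.1 equiv, all present from the start), AcOH, cat. HBr, dark, rt → 50 °C; aq. NaHSO3 quench
Reagents that add atoms: bromine, BrBr
Why: Acid-catalysed enolisation of 8 toward its α-methylene (future C2) and capture of the enol by Br2 should give 9, loss of HBr across C2–C3 gives the 4H-cyclohexa-2,5-dienone 10, and this keto tautomer of a phenol aromatises at once to 11 by moving the C4 hydrogen to oxygen. Phenol 11 then undergoes ordinary electrophilic substitution, first at the open ortho carbon C2 (12) and then at C6 between the hydroxyl and the C5 bromine, so that the C2–Br and C6–Br bonds are both made in this flask and the equation balances at three Br2 in and four HBr out. The closest known reaction type is the aromatising α-bromination–dehydrobromination of cyclohexanones and cyclohexenones to bromophenols with Br2 in acetic acid. No ring is closed and no stereocentre is created; the sp3 centres of 8 and 9 are destroyed. Site selectivity is secured because C2 and C6 are the only carbons ortho to the new hydroxyl, the para carbon is blocked by the ether, C3 is served only by the weak donor oxygen of an electron-poor aryloxy group, ring B has no free position, and an enol bromination that strays to C6 or C4 (through the extended dienol) either places bromine where it is wanted or loses HBr toward C3 to reach the same arene. The C5 bromine is kept because it is vinylic and bromide is the only nucleophile present, and the aryloxy group is kept because no enol of 8 pushes electrons toward the C4–O bond, a C4 cation would be vinylogously α to the carbonyl, and with all the bromine present from the outset each enol should be brominated far faster than it can ionise.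

Step 7
Reactants: 13 2,3,6-tribromo-4-(3,4,6-tribromo-2,5-dimethoxyphenoxy)phenol
Product: 14 2,3,5-tribromo-6-(2,3,5-tribromo-4-hydroxyphenoxy)benzene-1,4-diol (CNP0277646.0)
Conditions: BBr3 (5 equiv), CH2Cl2, −78 °C → rt; ice-water quench, aq. Na2S2O4 wash under Ar
Reagents that add atoms: none
Why: Lewis-acid cleavage of aryl methyl ethers with BBr3: boron binds each methoxy oxygen and bromide removes the methyl group by SN2, the diaryl ether and the C–Br bonds offer no sp3 carbon to attack and survive, and the dithionite wash keeps the ring B hydroquinone in its reduced form.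

**Compound list**

1 | 2,5-dimethoxyphenol | COc1ccc(OC)c(O)c1 | starting material
2 | 1,4-dioxaspiro[4.5]dec-6-en-8-one | O=C1C=CC2(CC1)OCCO2 | starting material
3 | 3,4,6-tribromo-2,5-dimethoxyphenol | Oc1c(OC)c(Br)c(Br)c(OC)c1Br | intermediate
4 | trans-6,7-dibromo-1,4-dioxaspiro[4.5]decan-8-one (racemic, one enantiomer drawn; not isolated) | O=C1[C@H](Br)[C@@H](Br)C2(CC1)OCCO2 | intermediate
5 | 7-bromo-1,4-dioxaspiro[4.5]dec-6-en-8-one | O=C1C(Br)=CC2(CC1)OCCO2 | intermediate
6 | 7-bromo-1,4-dioxaspiro[4.5]dec-6-en-8-ol (racemic) | OC1CCC2(C=C1Br)OCCO2 | intermediate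
7 | 7-bromo-8-(3,4,6-tribromo-2,5-dimethoxyphenoxy)-1,4-dioxaspiro[4.5]dec-6-ene (racemic) | COc1c(Br)c(Br)c(OC)c(Br)c1OC1CCC2(C=C1Br)OCCO2 | intermediate
8 | 3-bromo-4-(3,4,6-tribromo-2,5-dimethoxyphenoxy)cyclohex-2-en-1-one (racemic) | O=C1C=C(Br)C(Oc2c(OC)c(Br)c(Br)c(OC)c2Br)CC1 | intermediate
9 | 3,6-dibromo-4-(3,4,6-tribromo-2,5-dimethoxyphenoxy)cyclohex-2-en-1-one (racemic, mixture of C6 epimers; not isolated) | O=C1C=C(Br)C(Oc2c(OC)c(Br)c(Br)c(OC)c2Br)CC1Br | intermediate
10 | 3-bromo-4-(3,4,6-tribromo-2,5-dimethoxyphenoxy)cyclohexa-2,5-dien-1-one (racemic; not isolated) | O=C1C=CC(Oc2c(OC)c(Br)c(Br)c(OC)c2Br)C(Br)=C1 | intermediate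
11 | 3-bromo-4-(3,4,6-tribromo-2,5-dimethoxyphenoxy)phenol (not isolated) | Oc1ccc(Oc2c(OC)c(Br)c(Br)c(OC)c2Br)c(Br)c1 | intermediate
12 | 2,5-dibromo-4-(3,4,6-tribromo-2,5-dimethoxyphenoxy)phenol (not isolated) | Oc1cc(Br)c(Oc2c(OC)c(Br)c(Br)c(OC)c2Br)cc1Br | intermediate
13 | 2,3,6-tribromo-4-(3,4,6-tribromo-2,5-dimethoxyphenoxy)phenol | Oc1c(Br)cc(Oc2c(OC)c(Br)c(Br)c(OC)c2Br)c(Br)c1Br | intermediate
14 | 2,3,5-tribromo-6-(2,3,5-tribromo-4-hydroxyphenoxy)benzene-1,4-diol | Oc1c(Br)cc(Oc2c(O)c(Br)c(Br)c(O)c2Br)c(Br)c1Br | target

Total step count: 7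
Longest linear sequence: 6 steps (2 → 5 → 6 → 7 → 8 → 13 → 14)

**Steps most likely to fail**

Step 6. The sequence may stall before dehydrobromination. The HBr that builds up may cleave the allylic C4–O bond while C4 is still sp3. Surplus bromine may also attack C4 ipso and oxidatively strip the aryloxy group. The fallback separates dehydrogenation from halogenation and keeps acid away until ring A is aromatic.
- It sets out from 8. Kinetic deprotonation with LiN(SiMe3)2 in THF at −78 °C would give the cross-conjugated lithium dienolate F1.
- PhSeCl would trap it as 3-bromo-6-(phenylselanyl)-4-(3,4,6-tribromo-2,5-dimethoxyphenoxy)cyclohex-2-en-1-one F2.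
- H2O2 in CH2Cl2/pyridine at 0 °C would oxidise this to the selenoxide F3, whose syn elimination leads through 10 to phenol 11, now isolated.
- Br2 (2 equiv) in AcOH at room temperature would then carry 11 through 12 and come back to the route at 13.

Step 4. Displacement at a secondary allylic carbon by a phenol substituted at both ortho positions may be slow. Elimination to the diene, or alkylation of the reduced azodicarboxylate, could then take over. The fallback uses a preformed electrophile and a phenoxide in place of in situ hydroxyl activation.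
- It sets out from 6. Appel bromination (CBr4, PPh3, CH2Cl2, 0 °C) would give 7,8-dibromo-1,4-dioxaspiro[4.5]dec-6-ene F4.
- Williamson alkylation of 3 with F4 (Cs2CO3, DMF, rt) would come back to the route at 7. Alkylation of phenoxides by 2,3-dibromocyclohexenes is well established.

Step 1. The third bromination, at a carbon activated by only one methoxy group and deactivated by two bromines, may stall. Forcing it may bring oxidation or demethylation of the electron-rich ring. The fallback installs the last bromine by directed metalation instead of electrophilic substitution.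
- It sets out from 1. Br2 (2 equiv, CH2Cl2, 0 °C) would give 4,6-dibromo-2,5-dimethoxyphenol F5.
- MOMCl and iPr2NEt would give 4,6-dibromo-2,5-dimethoxyphenyl methoxymethyl ether F6.
- (2,2,6,6-Tetramethylpiperidyl)MgCl·LiCl in THF at −20 °C would remove the only ring hydrogen, flanked by OMe and Br, to give the arylmagnesium chloride F7.
- BrCl2C–CCl2Br would convert this into 3,4,6-tribromo-2,5-dimethoxyphenyl methoxymethyl ether F8.
- HCl in MeOH would come back to the route at 3.

**Further compounds**

F1 | step 6 | lithium 3-bromo-4-(3,4,6-tribromo-2,5-dimethoxyphenoxy)cyclohexa-1,5-dien-1-olate (racemic) | [Li]OC1=CCC(Oc2c(OC)c(Br)c(Br)c(OC)c2Br)C(Br)=C1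
F2 | step 6 | 3-bromo-6-(phenylselanyl)-4-(3,4,6-tribromo-2,5-dimethoxyphenoxy)cyclohex-2-en-1-one (racemic, epimer mixture) | O=C1C=C(Br)C(Oc2c(OC)c(Br)c(Br)c(OC)c2Br)CC1[Se]c1ccccc1
F3 | step 6 | 3-bromo-6-(phenylseleninyl)-4-(3,4,6-tribromo-2,5-dimethoxyphenoxy)cyclohex-2-en-1-one (racemic, isomer mixture) | O=C1C=C(Br)C(Oc2c(OC)c(Br)c(Br)c(OC)c2Br)CC1[Se](=O)c1ccccc1
F4 | step 4 | 7,8-dibromo-1,4-dioxaspiro[4.5]dec-6-ene (racemic) | BrC1CCC2(C=C1Br)OCCO2
F5 | step 1 | 4,6-dibromo-2,5-dimethoxyphenol | COc1cc(Br)c(OC)c(Br)c1O
F6 | step 1 | 4,6-dibromo-2,5-dimethoxyphenyl methoxymethyl ether | COCOc1c(OC)cc(Br)c(OC)c1Br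
F7 | step 1 | [4,6-dibromo-2,5-dimethoxy-3-(methoxymethoxy)phenyl]magnesium chloride | COCOc1c(OC)c([Mg]Cl)c(Br)c(OC)c1Br
F8 | step 1 | 3,4,6-tribromo-2,5-dimethoxyphenyl methoxymethyl ether | COCOc1c(OC)c(Br)c(Br)c(OC)c1Br
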